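**Retrosynthetic overview**

- Feature: in the benzene ring of the benzofuran, C5' (hydroxyl) and C6' (acetyl) are adjacent and C4' and C7' carry hydrogen. This is the pattern left when a ketene carbon (future C5') closes onto the acetyl-bearing alkene carbon of an enone (future C6') across the C2=C3 bond of a furan (future C7a'–C3a').
- Benzene ring (formed last): C5'–C6' bond by Ac2O/NaOAc ketene formation from a furan-3-ylacetic acid and six-electron electrocyclisation. The two aryl acetates are then removed beside the primary acetate.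
- Pyran C5–furan C5 bond: Suzuki coupling of a dihydropyran-5-yl boronate with a 5-bromofuran that already carries the free acetic acid and the (E)-enone.
- Pyran ring (formed first): an Evans syn aldol of (R)-4-benzyl-3-(pent-4-ynoyl)oxazolidin-2-one with O-silyl vanillin sets C2 (R) and C3 (S). A tungsten-vinylidene endo cycloisomerisation of the alkynol then closes O1–C6.
- Furan fragment: methyl 2-(furan-3-yl)acetate by C2 formylation, C5 bromination, Wittig olefination and saponification.

Key step: step 14

Remark on the chemistry: once the furyl enone sits on C5 of the pyran, O1 becomes a vinylogous enolate leaving group. The guaiacyl oxygen is therefore kept acetylated until the last, near-neutral step, so that no para-phenoxide can open the C2–O1 bond (quinone methide) and scramble C2.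

**Route**

Step 1
Reactants: 1 vanillin (4-hydroxy-3-methoxybenzaldehyde)
Product: 2 4-[(tert-butyldimethylsilyl)oxy]-3-methoxybenzaldehyde
Conditions: TBSCl, imidazole, DMF, rt
Reagents that add atoms: tert-butyldimethylsilyl chloride, CC(C)(C)[Si](C)(C)Cl
Why: Silylation of the phenol gives an aldehyde whose protecting group survives the boron aldol, its peroxide work-up, the amine/light cyclisation and LiBH4, none of which an aryl acetate would tolerate.

Step 2
Reactants: 3 (R)-4-benzyloxazolidin-2-one; 4 pent-4-ynoic acid
Product: 6 (R)-4-benzyl-3-(pent-4-ynoyl)oxazolidin-2-one, via mixed pivalic anhydride 5 (not isolated)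
Conditions: 4, PivCl, Et3N, THF, −20 °C; then 3, LiCl, −20 °C → rt
Reagents that add atoms: none
Why: N-Acylation of the Evans oxazolidinone through the pivalic mixed anhydride (LiCl-activated), which is attacked at its unhindered pentynoyl carbonyl.

Step 3
Reactants: 6 (R)-4-benzyl-3-(pent-4-ynoyl)oxazolidin-2-one; 2 4-[(tert-butyldimethylsilyl)oxy]-3-methoxybenzaldehyde
Product: 9 (R)-4-benzyl-3-[(2R)-2-{(R)-[4-(tert-butyldimethylsilyloxy)-3-methoxyphenyl](hydroxy)methyl}pent-4-ynoyl]oxazolidin-2-one, via dibutylboron Z-enolate 7 (not isolated), via dibutylboron aldolate 8 (not isolated)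
Conditions: Bu2BOTf, i-Pr2NEt, CH2Cl2, −78 → 0 °C; then 2, −78 → 0 °C; pH 7 buffer, MeOH, H2O2, 0 °C
Reagents that add atoms: none
Why: Evans syn aldol reaction: the Z boron enolate adds through a chair Zimmerman–Traxler transition state on the enolate face turned away from the benzyl group of the (R)-auxiliary, which sets the (2R,3R) syn pair that becomes C3 and C2 of the pyran (syn in the chain corresponds to trans in the ring).

Step 4
Reactants: 9 syn aldol adduct
Product: 10 (R)-4-benzyl-3-{(2R,3R)-2-[4-(tert-butyldimethylsilyloxy)-3-methoxyphenyl]-3,4-dihydro-2H-pyran-3-carbonyl}oxazolidin-2-one (2,3-trans)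
Conditions: W(CO)6 (25 mol %), Et3N, THF, hν (350 nm), 55 °C
Reagents that add atoms: none
Why: Endo-selective alkynol cycloisomerisation through a tungsten vinylidene: the photogenerated W(CO)5 fragment isomerises the terminal alkyne to a vinylidene, the benzylic hydroxyl adds to its metal-bound carbon and protonolysis releases the 3,4-dihydro-2H-pyran (O1–C6 bond) with both stereocentres untouched.

Step 5
Reactants: 10 dihydropyran imide
Product: 11 {(2R,3S)-2-[4-(tert-butyldimethylsilyloxy)-3-methoxyphenyl]-3,4-dihydro-2H-pyran-3-yl}methanol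
Conditions: LiBH4, MeOH (2 equiv), THF, 0 °C
Reagents that add atoms: none
Why: Reductive cleavage of the N-acyl oxazolidinone at the exocyclic carbonyl with LiBH4 gives the primary alcohol and returns the auxiliary, the enol ether and the silyl ether being inert to borohydride.

Step 6
Reactants: 11 silyl-protected pyranyl methanol
Product: 13 [(2R,3S)-2-(4-acetoxy-3-methoxyphenyl)-3,4-dihydro-2H-pyran-3-yl]methyl acetate, via tetrabutylammonium phenoxide 12 (not isolated)
Conditions: TBAF, THF, 0 °C; then Ac2O, Et3N, DMAP (cat.), 0 °C → rt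
Reagents that add atoms: acetic anhydride, CC(=O)OC(C)=O
Why: Fluoride desilylation followed in the same flask by DMAP-catalysed acetylation installs both acetates at once; the phenoxide is harmless here because O1 of this enol ether is not yet a good leaving group.

Step 7
Reactants: 13 pyran diacetate
Product: 14 [(2R,3S)-2-(4-acetoxy-3-methoxyphenyl)-5-iodo-3,4-dihydro-2H-pyran-3-yl]methyl acetate
Conditions: NIS, AgNO3 (20 mol %), MeCN, 70 °C
Reagents that add atoms: N-iodosuccinimide, O=C1CCC(=O)N1I
Why: Electrophilic iodination of a glycal-type enol ether at its β-carbon (iodonium addition at C5, then loss of the C5 proton), the method used to make 2-iodoglycals; the enol ether is far more nucleophilic than the acetylated guaiacyl ring.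

Step 8
Reactants: 14 iodo-dihydropyran
Product: 15 [(2R,3S)-2-(4-acetoxy-3-methoxyphenyl)-5-(4,4,5,5-tetramethyl-1,3,2-dioxaborolan-2-yl)-3,4-dihydro-2H-pyran-3-yl]methyl acetate
Conditions: B2pin2, PdCl2(dppf) (5 mol %), KOAc, 1,4-dioxane, 80 °C
Reagents that add atoms: bis(pinacolato)diboron, CC1(C)OB(OC1(C)C)B1OC(C)(C)C(C)(C)O1
Why: Miyaura borylation of the alkenyl iodide, with potassium acetate as a base that cannot cleave the two acetates.

Step 9
Reactants: 16 methyl 2-(furan-3-yl)acetate
Product: 18 methyl 2-(2-formylfuran-3-yl)acetate, via iminium chloride 17 (not isolated)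
Conditions: POCl3, DMF, 1,2-dichloroethane, 0 °C → rt; then H2O
Reagents that add atoms: N,N-dimethylformamide, CN(C)C=O; water, O
Why: Vilsmeier–Haack formylation, which on 3-alkylfurans goes mainly to C2 (the α-position next to the alkyl group, as with 3-methylfuran); the minor C5 aldehyde should be removable by chromatography.

Step 10
Reactants: 18 methyl 2-(2-formylfuran-3-yl)acetate
Product: 19 methyl 2-(5-bromo-2-formylfuran-3-yl)acetate
Conditions: NBS, DMF, 40 °C, dark
Reagents that add atoms: N-bromosuccinimide, O=C1CCC(=O)N1Br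
Why: Electrophilic aromatic bromination at C5, the only free α-position of the 2-furaldehyde (the preparation of 5-bromofurfural is the model), under ionic conditions that spare the CH2 group.

Step 11
Reactants: 19 methyl 2-(5-bromo-2-formylfuran-3-yl)acetate; 20 1-(triphenylphosphoranylidene)propan-2-one
Product: 21 methyl 2-{5-bromo-2-[(E)-3-oxobut-1-en-1-yl]furan-3-yl}acetate
Conditions: toluene, 80 °C
Reagents that add atoms: none
Why: Wittig olefination with a ketone-stabilised ylide, which should give the (E)-enone required for the later ring closure.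

Step 12
Reactants: 21 bromofuryl enone methyl ester
Product: 22 2-{5-bromo-2-[(E)-3-oxobut-1-en-1-yl]furan-3-yl}acetic acid
Conditions: LiOH·H2O, THF/H2O (3:1), 0 °C; then 1 M HCl to pH 3
Reagents that add atoms: lithium hydroxide, [Li+].[OH-]
Why: Saponification is done on this fragment, which has no acetates, so that the acid is carried unprotected and no ester has to be cleaved after the coupling (an allyl ester would not survive the palladium steps and a simple ester could not be removed beside the acetates).

Step 13
Reactants: 15 dihydropyranyl pinacol boronate; 22 bromofuryl enone acid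
Product: 23 2-{5-[(2R,3S)-3-(acetoxymethyl)-2-(4-acetoxy-3-methoxyphenyl)-3,4-dihydro-2H-pyran-5-yl]-2-[(E)-3-oxobut-1-en-1-yl]furan-3-yl}acetic acid
Conditions: PdCl2(dppf) (5 mol %), CsF (4 equiv), anhydrous 1,4-dioxane, 70 °C; work-up with aqueous citric acid
Reagents that add atoms: none
Why: Suzuki–Miyaura coupling of the alkenyl pinacol boronate with the electron-poor 2-bromofuran under anhydrous fluoride activation, conditions under which the acid reacts as its caesium carboxylate and the aryl and alkyl acetates should stay on.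

Step 14
Reactants: 23 furan-3-ylacetic acid carrying the (E)-enone and the pyran
Product: 28 propolis-benzofuran A with both phenols acetylated, via mixed acetic anhydride 24 (not isolated), via furyl ketene 25 (not isolated), via cyclohexadienone 26 (not isolated), via phenol 27 (not isolated)
Conditions: Ac2O, NaOAc (3 equiv), 100 °C, 0.02 M
Reagents that add atoms: acetic anhydride, CC(=O)OC(C)=O
Why: Ac2O converts the acid into its mixed anhydride, and acetate removes the acidic furylic α-proton with loss of acetate to give the furyl ketene. The ketene C=C, the furan C2=C3 bond and the (E)-enone C=C form a hexatriene whose ends, the ketene carbonyl carbon (future C5') and the acetyl-bearing alkene carbon (future C6'), are joined by a thermal six-electron electrocyclisation; the closest known reactions are the dienylketene closure that ends a Danheiser benzannulation and the Ac2O–NaOAc cyclisation of Stobbe-type dienoic acids to acetoxy-arenes and acetoxybenzofurans. The six-membered carbocycle closes in a disrotatory six-electron mode, and the resulting 6-acetylcyclohexa-2,4-dienone should enolise at once to the 5'-phenol, which is acetylated in the same medium. No lasting stereocentre is formed, because the sp3 carbon of the dienone is lost on aromatisation and C2 and C3 of the pyran take no part. The regiochemistry follows from connectivity alone, since the furan holds the central double bond cis and the acetyl group already sits on the terminal carbon; the step needs only the E enone (hydrogen, not acetyl, turned into the closing ring, secured by the stabilised ylide) and ketene formation at the single carboxylic acid. High dilution and the acetate-buffered medium are chosen so that the ketene closes on itself before it can add to the pyran enol ether, and the acetylated guaiacyl ring cannot open the pyran.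

Step 15
Reactants: 28 di-O-acetyl propolis-benzofuran A
Product: 29 propolis-benzofuran A
Conditions: NH4OAc (10 equiv), MeOH/H2O (4:1), rt
Reagents that add atoms: none
Why: Ammonium acetate in aqueous methanol cleaves phenyl acetates by near-neutral aminolysis much faster than alkyl acetates, so both phenols should be freed while the primary acetate and the C2 benzylic ether (sensitive to phenoxide at high pH) are kept.

**Compound list**

1 | vanillin | COc1cc(C=O)ccc1O | starting material
2 | 4-[(tert-butyldimethylsilyl)oxy]-3-methoxybenzaldehyde | COc1cc(C=O)ccc1O[Si](C)(C)C(C)(C)C | intermediate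
3 | (R)-4-benzyloxazolidin-2-one | O=C1N[C@H](Cc2ccccc2)CO1 | starting material
4 | pent-4-ynoic acid | C#CCCC(=O)O | starting material
5 | pent-4-ynoic pivalic anhydride | C#CCCC(=O)OC(=O)C(C)(C)C | intermediate (not isolated)
6 | (R)-4-benzyl-3-(pent-4-ynoyl)oxazolidin-2-one | C#CCCC(=O)N1[C@H](Cc2ccccc2)COC1=O | intermediate
7 | dibutylboron (Z)-enolate of 6 | C#CC/C=C(\OB(CCCC)CCCC)N1[C@H](Cc2ccccc2)COC1=O | intermediate (not isolated)
8 | dibutylboron aldolate of 9 | COc1cc([C@H](OB(CCCC)CCCC)[C@@H](CC#C)C(=O)N2[C@H](Cc3ccccc3)COC2=O)ccc1O[Si](C)(C)C(C)(C)C | intermediate (not isolated)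
9 | (R)-4-benzyl-3-[(2R)-2-{(R)-[4-(tert-butyldimethylsilyloxy)-3-methoxyphenyl](hydroxy)methyl}pent-4-ynoyl]oxazolidin-2-one | COc1cc([C@H](O)[C@@H](CC#C)C(=O)N2[C@H](Cc3ccccc3)COC2=O)ccc1O[Si](C)(C)C(C)(C)C | intermediate
10 | (R)-4-benzyl-3-{(2R,3R)-2-[4-(tert-butyldimethylsilyloxy)-3-methoxyphenyl]-3,4-dihydro-2H-pyran-3-carbonyl}oxazolidin-2-one | COc1cc([C@@H]2OC=CC[C@H]2C(=O)N3[C@H](Cc4ccccc4)COC3=O)ccc1O[Si](C)(C)C(C)(C)C | intermediate
11 | {(2R,3S)-2-[4-(tert-butyldimethylsilyloxy)-3-methoxyphenyl]-3,4-dihydro-2H-pyran-3-yl}methanol | COc1cc([C@@H]2OC=CC[C@H]2CO)ccc1O[Si](C)(C)C(C)(C)C | intermediate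
12 | tetrabutylammonium 4-[(2R,3S)-3-(hydroxymethyl)-3,4-dihydro-2H-pyran-2-yl]-2-methoxyphenoxide | COc1cc([C@@H]2OC=CC[C@H]2CO)ccc1[O-].CCCC[N+](CCCC)(CCCC)CCCC | intermediate (not isolated)
13 | [(2R,3S)-2-(4-acetoxy-3-methoxyphenyl)-3,4-dihydro-2H-pyran-3-yl]methyl acetate | COc1cc([C@@H]2OC=CC[C@H]2COC(C)=O)ccc1OC(C)=O | intermediate
14 | [(2R,3S)-2-(4-acetoxy-3-methoxyphenyl)-5-iodo-3,4-dihydro-2H-pyran-3-yl]methyl acetate | COc1cc([C@@H]2OC=C(I)C[C@H]2COC(C)=O)ccc1OC(C)=O | intermediate
15 | [(2R,3S)-2-(4-acetoxy-3-methoxyphenyl)-5-(4,4,5,5-tetramethyl-1,3,2-dioxaborolan-2-yl)-3,4-dihydro-2H-pyran-3-yl]methyl acetate | COc1cc([C@@H]2OC=C(B3OC(C)(C)C(C)(C)O3)C[C@H]2COC(C)=O)ccc1OC(C)=O | intermediate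
16 | methyl 2-(furan-3-yl)acetate | COC(=O)Cc1ccoc1 | starting material
17 | N-{[3-(2-methoxy-2-oxoethyl)furan-2-yl]methylidene}-N-methylmethanaminium chloride | COC(=O)Cc1ccoc1C=[N+](C)C.[Cl-] | intermediate (not isolated)
18 | methyl 2-(2-formylfuran-3-yl)acetate | COC(=O)Cc1ccoc1C=O | intermediate
19 | methyl 2-(5-bromo-2-formylfuran-3-yl)acetate | COC(=O)Cc1cc(Br)oc1C=O | intermediate
20 | 1-(triphenylphosphoranylidene)propan-2-one | CC(=O)C=P(c1ccccc1)(c1ccccc1)c1ccccc1 | starting material
21 | methyl 2-{5-bromo-2-[(E)-3-oxobut-1-en-1-yl]furan-3-yl}acetate | COC(=O)Cc1cc(Br)oc1/C=C/C(C)=O | intermediate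
22 | 2-{5-bromo-2-[(E)-3-oxobut-1-en-1-yl]furan-3-yl}acetic acid | OC(=O)Cc1cc(Br)oc1/C=C/C(C)=O | intermediate
23 | 2-{5-[(2R,3S)-3-(acetoxymethyl)-2-(4-acetoxy-3-methoxyphenyl)-3,4-dihydro-2H-pyran-5-yl]-2-[(E)-3-oxobut-1-en-1-yl]furan-3-yl}acetic acid | COc1cc([C@@H]2OC=C(c3cc(CC(=O)O)c(/C=C/C(C)=O)o3)C[C@H]2COC(C)=O)ccc1OC(C)=O | intermediate
24 | mixed acetic anhydride of 23 | COc1cc([C@@H]2OC=C(c3cc(CC(=O)OC(C)=O)c(/C=C/C(C)=O)o3)C[C@H]2COC(C)=O)ccc1OC(C)=O | intermediate (not isolated)
25 | furan-3-yl ketene derived from 23 | COc1cc([C@@H]2OC=C(c3cc(C=C=O)c(/C=C/C(C)=O)o3)C[C@H]2COC(C)=O)ccc1OC(C)=O | intermediate (not isolated)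
26 | 6-acetyl-1-benzofuran-5(6H)-one carrying the pyran at C2' (either configuration at C6') | COc1cc([C@@H]2OC=C(C3=CC4=CC(=O)C(C(C)=O)C=C4O3)C[C@H]2COC(C)=O)ccc1OC(C)=O | intermediate (not isolated)
27 | propolis-benzofuran A acetylated only at the guaiacyl oxygen | COc1cc([C@@H]2OC=C(c3cc4cc(O)c(C(C)=O)cc4o3)C[C@H]2COC(C)=O)ccc1OC(C)=O | intermediate (not isolated)
28 | propolis-benzofuran A with both phenols acetylated | COc1cc([C@@H]2OC=C(c3cc4cc(OC(C)=O)c(C(C)=O)cc4o3)C[C@H]2COC(C)=O)ccc1OC(C)=O | intermediate
29 | propolis-benzofuran A, (2R,3S) | COc1cc([C@@H]2OC=C(c3cc4cc(O)c(C(C)=O)cc4o3)C[C@H]2COC(C)=O)ccc1O | target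

**Step count and risks**

Total: 15 steps. Longest linear sequence: 10 steps (steps 2 to 8, then 13 to 15).

Steps most likely to fail:

1. Step 14. The ketene may be intercepted by the electron-rich pyran enol ether of a second molecule, or the hot anhydride medium may acetolyse the enol ether or the C2 benzylic ether before ring closure is complete. Fallback: the same ring closure is moved onto the small fragment, so that the pyran never meets the ketene conditions. It sets out from acid 22: Ac2O/NaOAc at 100 °C should give 6-acetyl-2-bromo-1-benzofuran-5-yl acetate F1. Coupling of F1 with boronate 15 under the conditions of step 13 (PdCl2(dppf), CsF, dioxane, 70 °C) comes back to the route at 28.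

2. Step 13. Fluoride or adventitious hydroxide may take off the aryl acetate, after which the para-phenoxide can expel O1 from C2 and erode the C2 configuration; the carboxylic acid may also protodeboronate the electron-rich alkenyl boronate before transmetalation. Fallback: a base-free Stille coupling with reversed polarity. It sets out from bromo ester 21 and iodide 14. Stannylation of 21 (Me3SnSnMe3, Pd(PPh3)4, toluene, 90 °C) gives methyl 2-{2-[(E)-3-oxobut-1-en-1-yl]-5-(trimethylstannyl)furan-3-yl}acetate F2. Neutral ester cleavage with Me3SnOH (1,2-dichloroethane, 70 °C) gives 2-{2-[(E)-3-oxobut-1-en-1-yl]-5-(trimethylstannyl)furan-3-yl}acetic acid F3. F3 is coupled with 14 (Pd2(dba)3, AsPh3, CuI, DMF, 40 °C), which comes back to the route at 23.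

3. Step 4. Under amine, heat and light the β-hydroxy imide may undergo retro-aldol cleavage or acyl transfer, or its hydrogen-bonded hydroxyl may add too slowly to the vinylidene. Fallback: the enol ether is made through a lactol instead of a metal vinylidene. It sets out from aldol adduct 9: anti-Markovnikov hydroboration of the alkyne with Cy2BH (THF, 0 °C) and buffered oxidation (pH 7, H2O2) give the aldehyde, which should close to (R)-4-benzyl-3-{(2R,3R)-2-[4-(tert-butyldimethylsilyloxy)-3-methoxyphenyl]-6-hydroxytetrahydro-2H-pyran-3-carbonyl}oxazolidin-2-one F4 (both anomers). Dehydration with MsCl/Et3N (CH2Cl2, 0 °C → reflux) comes back to the route at 10.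

Further compounds
F1 | step 14 | 6-acetyl-2-bromo-1-benzofuran-5-yl acetate | CC(=O)Oc1cc2cc(Br)oc2cc1C(C)=O
F2 | step 13 | methyl 2-{2-[(E)-3-oxobut-1-en-1-yl]-5-(trimethylstannyl)furan-3-yl}acetate | COC(=O)Cc1cc([Sn](C)(C)C)oc1/C=C/C(C)=O
F3 | step 13 | 2-{2-[(E)-3-oxobut-1-en-1-yl]-5-(trimethylstannyl)furan-3-yl}acetic acid | OC(=O)Cc1cc([Sn](C)(C)C)oc1/C=C/C(C)=O
F4 | step 4 | (R)-4-benzyl-3-{(2R,3R)-2-[4-(tert-butyldimethylsilyloxy)-3-methoxyphenyl]-6-hydroxytetrahydro-2H-pyran-3-carbonyl}oxazolidin-2-one | COc1cc([C@@H]2OC(O)CC[C@H]2C(=O)N3[C@H](Cc4ccccc4)COC3=O)ccc1O[Si](C)(C)C(C)(C)C
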